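TBS = tert-butyldimethylsilyl; prenyl = 3-methylbut-2-en-1-yl. Locants C2–C8a, O1 and 4' follow flavan numbering.

## Retrosynthetic overview

1. Feature: ring A is a phloroglucinol with six different positions (C4a–C4 side chain, C5–OMe, C6–H, C7–OH, C8–prenyl, C8a–O1). C8a/C6/C7/C8 map onto C1/C2/C3/C4 of a 3-alkoxy-4-prenylcyclobutenone, and C4a/C5 onto the two carbons of a methoxyalkyne.
2. Key disconnection, one operation: C4a–C8a and C5–C6 (benzannulation, ring A first), then O1–C2 (the new C8a–OH opens a C2–C3 trans-epoxide, ring C second). Ring B is bought.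
3. Alkyne fragment: the C4–alkyne bond comes from methoxyacetylide addition to a (2R,3S)-epoxy aldehyde made by Katsuki–Sharpless epoxidation (sets C2 and C3; C4 follows by Felkin–Anh control).
4. Cyclobutenone fragment: [2+2] of prenylketene with ethoxyacetylene, then OEt to O-allyl exchange. C4 alkylation of a cyclobutenone enolate is avoided because that enolate is an antiaromatic cyclobutadienolate.
5. End game: fluoride first and allyl removal last, so that no free 7-OH sits para to a C4 silyloxy leaving group under basic fluoride.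

Key step: step 9

Assumption: methyl p-coumarate, 5-methylhex-4-enoic acid and ethoxyacetylene (solution in hexanes) are taken as catalogue chemicals. The cyclobutenones are used as racemates because their only stereocentre becomes aromatic C8.

## Route

Step 1
Reactants: 1 methyl (E)-3-(4-hydroxyphenyl)prop-2-enoate (methyl p-coumarate)
Product: 2 methyl (E)-3-[4-(TBSO)phenyl]prop-2-enoate
Conditions: TBSCl, imidazole, DMF, 23 °C
Reagents that add atoms: tert-butyldimethylsilyl chloride, CC(C)(C)[Si](C)(C)Cl
Why: Imidazole-promoted O-silylation of a phenol masks O4' with a group that tolerates hydride, acetylide and heat and falls to fluoride.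

Step 2
Reactants: 2 methyl (E)-3-[4-(TBSO)phenyl]prop-2-enoate
Product: 3 (E)-3-[4-(TBSO)phenyl]prop-2-en-1-ol
Conditions: i-Bu2AlH (2.2 equiv), CH2Cl2, −78 °C; Na2SO4·10H2O
Reagents that add atoms: none
Why: 1,2-Reduction of an α,β-unsaturated ester with i-Bu2AlH gives the allylic alcohol without touching the alkene or the aryl silyl ether.

Step 3
Reactants: 3 (E)-3-[4-(TBSO)phenyl]prop-2-en-1-ol
Product: 4 [(2S,3S)-3-[4-(TBSO)phenyl]oxiran-2-yl]methanol
Conditions: Ti(OiPr)4 (10 mol %), L-(+)-diisopropyl tartrate (12 mol %), t-BuOOH (decane), 4 Å MS, CH2Cl2, −20 °C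
Reagents that add atoms: tert-butyl hydroperoxide, CC(C)(C)OO
Why: In the Katsuki–Sharpless asymmetric epoxidation, L-(+)-tartrate converts (E)-cinnamyl alcohols into the (2S,3S)-epoxy alcohols, which fixes the future C3 and the future C2 (to be inverted later), and catalytic loading over sieves at −20 °C limits Lewis-acid opening of the electron-rich aryl epoxide.

Step 4
Reactants: 4 [(2S,3S)-3-[4-(TBSO)phenyl]oxiran-2-yl]methanol
Product: 5 (2R,3S)-3-[4-(TBSO)phenyl]oxirane-2-carbaldehyde
Conditions: SO3·pyridine, DMSO, Et3N, CH2Cl2, 0 °C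
Reagents that add atoms: none
Why: The Parikh–Doering oxidation runs with amine present from the start, so the acid-labile aryl epoxide never meets free acid, and both epoxide centres are untouched (the C2 descriptor changes only by priority).

Step 5
Reactants: 5 (2R,3S)-3-[4-(TBSO)phenyl]oxirane-2-carbaldehyde; 6 chloroacetaldehyde dimethyl acetal
Product: 8 (1S)-1-[(2S,3S)-3-[4-(TBSO)phenyl]oxiran-2-yl]-3-methoxyprop-2-yn-1-ol, via lithium methoxyacetylide 7 (not isolated)
Conditions: 6 (1.5 equiv), LiNEt2 (3 equiv per 6, from n-BuLi and Et2NH), THF, −78 → 0 °C; then 5, −78 °C; H2O; Et3N-deactivated SiO2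
Reagents that add atoms: none
Why: Double elimination (MeOH, then HCl) and deprotonation of the chloroacetal give the alkoxyacetylide, and its 1,2-addition to the α,β-epoxy aldehyde follows the polar Felkin–Anh (Cornforth) mode, attacking anti to the epoxide C–O bond and past the small H, which sets the future C4 as (S), anti to the epoxide oxygen.

Step 6
Reactants: 8 (1S)-1-[(2S,3S)-3-[4-(TBSO)phenyl]oxiran-2-yl]-3-methoxyprop-2-yn-1-ol
Product: 9 methoxyalkyne bis-silyl ether (flavan numbering 2S,3R,4S): MeO–C≡C–C4H(OTBS)–[C3–C2 trans-epoxide]–C6H4-4-OTBS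
Conditions: TBSCl, imidazole, DMF, 23 °C
Reagents that add atoms: tert-butyldimethylsilyl chloride, CC(C)(C)[Si](C)(C)Cl
Why: Base-buffered O-silylation of the propargylic alcohol blocks Payne migration and Meyer–Schuster ionisation and avoids silyl triflate, which would attack the ynol ether.

Step 7
Reactants: 10 5-methylhex-4-enoic acid; 11 ethoxyacetylene
Product: 14 (±)-3-ethoxy-4-prenylcyclobut-2-en-1-one, via acid chloride 12 (not isolated), via prenylketene 13 (not isolated)
Conditions: (COCl)2, DMF (cat.), CH2Cl2, 0 → 23 °C, concentrate; then slow addition to 11 (3 equiv), Et3N, Et2O, 0 → 23 °C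
Reagents that add atoms: none
Why: Dehydrochlorination gives the aldoketene, which undergoes the known regioselective ketene–alkoxyalkyne [2+2] cycloaddition (carbonyl carbon to the unsubstituted alkyne carbon), placing ethoxy at C3 and prenyl at C4 without any cyclobutenone enolate.

Step 8
Reactants: 14 (±)-3-ethoxy-4-prenylcyclobut-2-en-1-one
Product: 15 (±)-3-(allyloxy)-4-prenylcyclobut-2-en-1-one
Conditions: allyl alcohol (solvent), camphor-10-sulfonic acid (2 mol %), 23 °C, EtOH stripped under reduced pressure
Reagents that add atoms: allyl alcohol, C=CCO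
Why: Acid-catalysed vinylogous transesterification (addition–elimination at C3 of the O-protonated enone) swaps ethoxy for allyloxy without breaking a C–H bond, so prenyl stays at C4, and interchange of the carbonyl and enol-ether carbons is degenerate in a four-membered ring.

Step 9
Reactants: 9 methoxyalkyne bis-silyl ether; 15 (±)-3-(allyloxy)-4-prenylcyclobut-2-en-1-one
Product: 21 (2R,3R,4S)-7-(allyloxy)-4-(TBSO)-2-[4-(TBSO)phenyl]-5-methoxy-8-prenylchroman-3-ol, via vinylketene 16 (not isolated), via alkenylcyclobutenone 17 (not isolated), via dienylketene 18 (not isolated), via cyclohexadienone 19 (not isolated), via epoxy phenol 20 (not isolated)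
Conditions: 15 (1.5 equiv, syringe pump) into 9, PhMe (0.1 M), 110 °C, base-washed glass, Ar; then pyridinium p-toluenesulfonate (5 mol %), 23 °C
Reagents that add atoms: none
Why: Proposed new method: conrotatory four-electron opening of 15 gives vinylketene 16, whose carbonyl carbon bonds to the nucleophilic alkyne carbon of 9 (future C4a) and whose alpha carbon bonds to the methoxy-bearing carbon (future C5) in a [2+2] cycloaddition to 17; a second four-electron opening gives dienylketene 18, six-electron electrocyclisation re-forms C8a–C8 (19) and tautomerisation delivers phenol 20, whose O1–H then attacks C2 of the epoxide. The closest known reaction types are the Danheiser benzannulation of cyclobutenones with alkoxyalkynes to resorcinol monoethers and the proton-assisted opening of aryl epoxides by ortho-phenols to flavan-3-ols; new are the 3-alkoxycyclobutenone partner, the epoxide-bearing ynol ether and the coupling of both events in one flask. Ring A closes by the 6π electrocyclisation of 18 and ring C by a 6-endo-tet epoxide opening. C2 is the only new stereocentre and is controlled by the epoxide: backside attack inverts (S) to (R), so the trans-epoxide of step 3 becomes the 2,3-trans pyran while C3 and C4 keep their bonds. The orientation in ring A is fixed by the polarisation of the ynol ether, and 6-endo over 5-exo opening is secured by benzylic stabilisation of developing charge at C2 by the 4-silyloxyphenyl ring under proton rather than phenoxide activation, which is why base is excluded and a trace of pyridinium p-toluenesulfonate completes the closure. The 110 °C ceiling keeps the allyl enol ether of 15 below its Claisen threshold and slow addition keeps the ketene from acylating the hydroxyl groups of 20 and 21.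

Step 10
Reactants: 21 (2R,3R,4S)-7-(allyloxy)-4-(TBSO)-2-[4-(TBSO)phenyl]-5-methoxy-8-prenylchroman-3-ol
Product: 22 (2R,3S,4S)-7-(allyloxy)-2-(4-hydroxyphenyl)-5-methoxy-8-prenylchroman-3,4-diol
Conditions: Bu4NF/AcOH (1:1, 3 equiv), THF, 0 → 23 °C
Reagents that add atoms: none
Why: Buffered fluoride-induced Si–O cleavage frees O4 and O4' while O7 is still allylated, so no para-phenoxide can expel the C4 oxygen as a quinone methide, and the buffer suppresses ring-opening epimerisation at C2.

Step 11
Reactants: 22 (2R,3S,4S)-7-(allyloxy)-2-(4-hydroxyphenyl)-5-methoxy-8-prenylchroman-3,4-diol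
Product: 23 5-O-methyl-8-prenylafzelechin-4β-ol
Conditions: Pd(PPh3)4 (5 mol %), morpholine (10 equiv), THF, 23 °C
Reagents that add atoms: none
Why: In this Tsuji–Trost-type deallylation, zerovalent palladium ionises only the aryl allyl ether to a π-allyl complex that morpholine captures, under near-neutral conditions that leave the C-prenyl group, the benzylic 4-OH and all three stereocentres untouched.

## Compound list

1 | methyl (E)-3-(4-hydroxyphenyl)prop-2-enoate | COC(=O)/C=C/c1ccc(O)cc1 | starting material
2 | methyl (E)-3-[4-(TBSO)phenyl]prop-2-enoate | COC(=O)/C=C/c1ccc(O[Si](C)(C)C(C)(C)C)cc1 | intermediate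
3 | (E)-3-[4-(TBSO)phenyl]prop-2-en-1-ol | OC/C=C/c1ccc(O[Si](C)(C)C(C)(C)C)cc1 | intermediate
4 | [(2S,3S)-3-[4-(TBSO)phenyl]oxiran-2-yl]methanol | OC[C@@H]1O[C@H]1c1ccc(O[Si](C)(C)C(C)(C)C)cc1 | intermediate
5 | (2R,3S)-3-[4-(TBSO)phenyl]oxirane-2-carbaldehyde | O=C[C@@H]1O[C@H]1c1ccc(O[Si](C)(C)C(C)(C)C)cc1 | intermediate
6 | chloroacetaldehyde dimethyl acetal | COC(CCl)OC | starting material
7 | lithium methoxyacetylide | [Li]C#COC | intermediate
8 | (1S)-1-[(2S,3S)-3-[4-(TBSO)phenyl]oxiran-2-yl]-3-methoxyprop-2-yn-1-ol (anti) | COC#C[C@H](O)[C@@H]1O[C@H]1c1ccc(O[Si](C)(C)C(C)(C)C)cc1 | intermediate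
9 | methoxyalkyne with C4 silyl ether and C2–C3 trans-epoxide (flavan numbering 2S,3R,4S) | COC#C[C@H](O[Si](C)(C)C(C)(C)C)[C@@H]1O[C@H]1c1ccc(O[Si](C)(C)C(C)(C)C)cc1 | intermediate
10 | 5-methylhex-4-enoic acid | CC(C)=CCCC(=O)O | starting material
11 | ethoxyacetylene | CCOC#C | starting material
12 | 5-methylhex-4-enoyl chloride | CC(C)=CCCC(=O)Cl | intermediate
13 | prenylketene (5-methylhexa-1,4-dien-1-one) | CC(C)=CCC=C=O | intermediate
14 | (±)-3-ethoxy-4-prenylcyclobut-2-en-1-one | CCOC1=CC(=O)C1CC=C(C)C | intermediate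
15 | (±)-3-(allyloxy)-4-prenylcyclobut-2-en-1-one | O=C1C=C(OCC=C)C1CC=C(C)C | intermediate
16 | vinylketene, (3Z)-3-(allyloxy)-7-methylocta-1,3,6-trien-1-one | O=C=C/C(OCC=C)=C/CC=C(C)C | intermediate
17 | [2+2] adduct: 3-methoxy-2-(side chain)-4-[(1Z)-1-(allyloxy)-5-methylhexa-1,4-dienyl]cyclobut-2-en-1-one (epimers at the ring sp3 carbon) | COC1=C([C@H](O[Si](C)(C)C(C)(C)C)[C@@H]2O[C@H]2c2ccc(O[Si](C)(C)C(C)(C)C)cc2)C(=O)C1/C(OCC=C)=C/CC=C(C)C | intermediate
18 | dienylketene O=C8a=C4a(side chain)–C5(OMe)=C6H–C7(O-allyl)=C8H–prenyl (C4a and C7 cis on C5=C6) | O=C=C(/C(OC)=C\C(OCC=C)=C\CC=C(C)C)[C@H](O[Si](C)(C)C(C)(C)C)[C@@H]1O[C@H]1c1ccc(O[Si](C)(C)C(C)(C)C)cc1 | intermediate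
19 | 6-prenylcyclohexa-2,4-dien-1-one tautomer of 20 (epimers at C8) | O=C1C(CC=C(C)C)C(OCC=C)=CC(OC)=C1[C@H](O[Si](C)(C)C(C)(C)C)[C@@H]1O[C@H]1c1ccc(O[Si](C)(C)C(C)(C)C)cc1 | intermediate
20 | epoxy phenol: ring A phenol (C8a–OH) with C4 silyl ether and C2–C3 trans-epoxide (2S,3R,4S) | COc1cc(OCC=C)c(CC=C(C)C)c(O)c1[C@H](O[Si](C)(C)C(C)(C)C)[C@@H]1O[C@H]1c1ccc(O[Si](C)(C)C(C)(C)C)cc1 | intermediate
21 | (2R,3R,4S)-7-(allyloxy)-4-(TBSO)-2-[4-(TBSO)phenyl]-5-methoxy-8-prenylchroman-3-ol (2,3-trans-3,4-cis) | COc1cc(OCC=C)c(CC=C(C)C)c2c1[C@H](O[Si](C)(C)C(C)(C)C)[C@H](O)[C@@H](c1ccc(O[Si](C)(C)C(C)(C)C)cc1)O2 | intermediate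
22 | (2R,3S,4S)-7-(allyloxy)-2-(4-hydroxyphenyl)-5-methoxy-8-prenylchroman-3,4-diol | COc1cc(OCC=C)c(CC=C(C)C)c2c1[C@H](O)[C@H](O)[C@@H](c1ccc(O)cc1)O2 | intermediate
23 | 5-O-methyl-8-prenylafzelechin-4β-ol, (2R,3S,4S) | COc1cc(O)c(CC=C(C)C)c2c1[C@H](O)[C@H](O)[C@@H](c1ccc(O)cc1)O2 | target

## Step count and risks

Total step count: 11. Longest linear sequence: 9 (steps 1–6, 9, 10, 11).

**Step 9 (bears the label).**
- What may go wrong:
  - the vinylogous-ester cyclobutenone may open too slowly below the temperature at which the allyl enol ether starts to rearrange;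
  - the hindered internal ynol ether may capture the ketene too slowly;
  - the epoxide may be lost on heating;
  - the epoxide may open 5-exo instead of 6-endo.
- Fallback (known chemistry; C4–C4a is made after ring A instead of during its formation). It sets out from 15, 7 and 5 and returns at 22.
  - Acetylide 7 is protonated with water and methoxyacetylene F1 is distilled into toluene.
  - The parent Danheiser benzannulation of 15 with excess F1 (sealed tube, 100 °C) gives 3-(allyloxy)-5-methoxy-2-prenylphenol F2, in which the future C4a is the only free ortho position.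
  - F2 is converted with Ti(OiPr)4 (i-PrOH distilled off) into its triisopropoxytitanium phenolate. This undergoes the known ortho-specific hydroxyalkylation with aldehyde 5 through a cyclic metal-bound transition state. The addition is not chelated to the epoxide and is therefore expected to be anti, giving the epoxy diol phenol F3.
  - Catalytic pyridinium p-toluenesulfonate then effects the known 6-endo opening to the 7-O-allyl-4'-O-silyl flavan-3,4-diol F4.
  - Bu4NF/AcOH removes the one silyl group to give 22.

**Step 5.**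
- What may go wrong: poor facial selectivity in the acetylide addition, Payne migration of the lithium alkoxide, or acid-triggered rearrangement of the propargylic ynol ether on isolation.
- Fallback (C4 set by hydride delivery instead of C–C bond formation). It sets out from crude 8 and returns at 8.
  - The mixture of 8 and its C4 epimer, the (1R)-alcohol F5, is oxidised with MnO2 in CH2Cl2 to the epoxy ynone F6.
  - Zn(BH4)2 in Et2O at −30 °C reduces F6 by the known erythro-selective reduction of α,β-epoxy ketones. The zinc bridges the carbonyl and epoxide oxygens and hydride comes from the open face, which converges both epimers on 8.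

**Step 8.**
- What may go wrong: migration of the ring double bond towards the prenyl-bearing carbon through ketonisation of the ketal intermediate, or ring cleavage by the alcohol.
- Fallback (the O7 group is brought in with the ynol ether, so no exchange is needed). It sets out from 10 and 9 and returns at 23.
  - The potassium alkoxide of 2-(trimethylsilyl)ethanol (KH) is added to trichloroethylene to give (E)-1,2-dichlorovinyl 2-(trimethylsilyl)ethyl ether F7.
  - n-BuLi (2 equiv) and then water give [2-(ethynyloxy)ethyl]trimethylsilane F8.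
  - Cycloaddition of F8 with ketene 13 (made from 10 via 12 as in step 7) gives 4-prenyl-3-[2-(trimethylsilyl)ethoxy]cyclobut-2-en-1-one F9. This has no sigmatropic pathway and takes the place of 15 in step 9, giving the 7-O-[2-(trimethylsilyl)ethyl] flavan F10.
  - Bu4NF first removes both silyl ethers at 23 °C. On warming it fragments the silylethyl aryl ether, at a stage when C4 carries only a poor leaving group, and gives 23 directly.

## Further compounds

F1 | step 9 | methoxyacetylene | COC#C
F2 | step 9 | 3-(allyloxy)-5-methoxy-2-(3-methylbut-2-en-1-yl)phenol | COc1cc(O)c(CC=C(C)C)c(OCC=C)c1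
F3 | step 9 | epoxy diol phenol (flavan numbering 2S,3S,4S; C4–OH free, 4'-OTBS) | COc1cc(OCC=C)c(CC=C(C)C)c(O)c1[C@H](O)[C@@H]1O[C@H]1c1ccc(O[Si](C)(C)C(C)(C)C)cc1
F4 | step 9 | (2R,3S,4S)-7-(allyloxy)-2-[4-(TBSO)phenyl]-5-methoxy-8-prenylchroman-3,4-diol | COc1cc(OCC=C)c(CC=C(C)C)c2c1[C@H](O)[C@H](O)[C@@H](c1ccc(O[Si](C)(C)C(C)(C)C)cc1)O2
F5 | step 5 | (1R)-1-[(2S,3S)-3-[4-(TBSO)phenyl]oxiran-2-yl]-3-methoxyprop-2-yn-1-ol (syn epimer) | COC#C[C@@H](O)[C@@H]1O[C@H]1c1ccc(O[Si](C)(C)C(C)(C)C)cc1
F6 | step 5 | 1-[(2R,3S)-3-[4-(TBSO)phenyl]oxiran-2-yl]-3-methoxyprop-2-yn-1-one | COC#CC(=O)[C@@H]1O[C@H]1c1ccc(O[Si](C)(C)C(C)(C)C)cc1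
F7 | step 8 | (E)-1,2-dichlorovinyl 2-(trimethylsilyl)ethyl ether | C[Si](C)(C)CCO/C(Cl)=C\Cl
F8 | step 8 | [2-(ethynyloxy)ethyl]trimethylsilane | C#COCC[Si](C)(C)C
F9 | step 8 | (±)-4-prenyl-3-[2-(trimethylsilyl)ethoxy]cyclobut-2-en-1-one | O=C1C=C(OCC[Si](C)(C)C)C1CC=C(C)C
F10 | step 8 | (2R,3R,4S)-4-(TBSO)-2-[4-(TBSO)phenyl]-5-methoxy-8-prenyl-7-[2-(trimethylsilyl)ethoxy]chroman-3-ol | COc1cc(OCC[Si](C)(C)C)c(CC=C(C)C)c2c1[C@H](O[Si](C)(C)C(C)(C)C)[C@H](O)[C@@H](c1ccc(O[Si](C)(C)C(C)(C)C)cc1)O2
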